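**Strategy**

Everything rests on disconnecting the acyclic side chain on both flanks of the cis C8=C9 alkene, at C7–C8 and C9–C10: since C7 and C10 are unbranched methylenes, C8 and C9 can be supplied by acetylene itself. In one operation the magnesium cuprate of the aryl-bearing C1–C7 arm adds syn to acetylene and the resulting Z-alkenylcuprate is alkylated by the C10–C17 iodide, creating both C–C bonds and the Z geometry; no ring is formed, and the resorcinol ring and C15 are spectators. The precursor is 7-[3,5-bis(methoxymethoxy)phenyl]heptylmagnesium bromide, combined with acetylene and a silyl-protected (S)-8-iodooctan-3-ol whose stereocentre derives from (S)-1,2-epoxybutane.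

Key step: step 11

Remark on the chemistry: the chain is numbered C1 (benzylic) to C17 and the target is (8Z,15S). Opening (S)-1,2-epoxybutane at its CH2 carbon changes neither the bonds at the stereocentre nor the CIP ranking, so the (S)-epoxide gives (15S). The 7 + 2 + 8 carbon count of the three components matches the target.

**Route**

Step 1
Reactants: 1 6-bromohexan-1-ol
Product: 2 (6-hydroxyhexyl)triphenylphosphonium bromide
Conditions: PPh3, MeCN, reflux; crystallise
Reagents that add atoms: triphenylphosphine, c1ccc(cc1)P(c1ccccc1)c1ccccc1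
Why: SN2 quaternisation of triphenylphosphine by the unhindered primary bromide (phosphonium salt formation) tolerates the free hydroxyl group.

Step 2
Reactants: 3 3,5-dihydroxybenzaldehyde
Product: 4 3,5-bis(methoxymethoxy)benzaldehyde
Conditions: MOMCl, i-Pr2NEt, CH2Cl2, 0 °C → rt
Reagents that add atoms: chloromethyl methyl ether, COCCl
Why: Base-mediated O-alkylation of both phenols with MOMCl (Williamson-type acetal ether formation) is routine for resorcinols and leaves the aldehyde untouched.

Step 3
Reactants: 2 (6-hydroxyhexyl)triphenylphosphonium bromide; 4 3,5-bis(methoxymethoxy)benzaldehyde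
Product: 6 7-[3,5-bis(methoxymethoxy)phenyl]hept-6-en-1-ol (E/Z mixture), via ylide alkoxide 5 (not isolated)
Conditions: 2, NaHMDS (2 equiv per 2), THF, 0 °C; then 4, −78 °C → rt
Reagents that add atoms: none
Why: Wittig olefination in which the first equivalent of base removes the hydroxyl proton and the second forms the non-stabilised ylide, which condenses with the non-enolisable aryl aldehyde; the alkene geometry is irrelevant because the double bond is saturated in step 4.

Step 4
Reactants: 6 7-[3,5-bis(methoxymethoxy)phenyl]hept-6-en-1-ol
Product: 7 7-[3,5-bis(methoxymethoxy)phenyl]heptan-1-ol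
Conditions: H2 (1 atm), 10% Pd/C, EtOAc, rt
Reagents that add atoms: none
Why: Heterogeneous catalytic hydrogenation saturates the styrenyl double bond under neutral conditions in which aryl MOM ethers, having no benzylic C–O bond, are stable.

Step 5
Reactants: 7 7-[3,5-bis(methoxymethoxy)phenyl]heptan-1-ol
Product: 8 1-(7-bromoheptyl)-3,5-bis(methoxymethoxy)benzene
Conditions: CBr4, PPh3, 2,6-lutidine (cat.), CH2Cl2, 0 °C
Reagents that add atoms: carbon tetrabromide, BrC(Br)(Br)Br
Why: Appel bromination replaces the primary hydroxyl by SN2 attack of bromide on the oxyphosphonium ion under near-neutral conditions, the lutidine buffering any HBr so that the MOM acetals survive.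

Step 6
Reactants: 8 1-(7-bromoheptyl)-3,5-bis(methoxymethoxy)benzene
Product: 9 7-[3,5-bis(methoxymethoxy)phenyl]heptylmagnesium bromide
Conditions: Mg turnings (I2-activated), Et2O, gentle reflux; titrated solution used directly
Reagents that add atoms: magnesium, [Mg]
Why: Grignard formation by oxidative insertion of magnesium into the primary C–Br bond is compatible with aryl MOM ethers, and diethyl ether is chosen because it is the preferred medium for the carbocupration that follows.

Step 7
Reactants: 10 (S)-1,2-epoxybutane; 11 benzyl 4-bromobutyl ether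
Product: 13 (3S)-8-(benzyloxy)octan-3-ol, via 4-(benzyloxy)butylmagnesium bromide 12 (not isolated)
Conditions: 11, Mg, THF, rt → 40 °C; then CuI (10 mol %), 10, −30 → 0 °C
Reagents that add atoms: none
Why: Copper-catalysed SN2 ring opening of the terminal epoxide by the alkyl Grignard reagent occurs at the unsubstituted CH2 carbon, so the C–O bond at the stereocentre is never broken and the (S) configuration of 10 becomes that of C15.

Step 8
Reactants: 13 (3S)-8-(benzyloxy)octan-3-ol
Product: 14 {[(3S)-8-(benzyloxy)octan-3-yl]oxy}(tert-butyl)dimethylsilane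
Conditions: TBSCl, imidazole, DMF, rt
Reagents that add atoms: tert-butyldimethylsilyl chloride, CC(C)(C)[Si](C)(C)Cl
Why: Imidazole-promoted silylation of the secondary alcohol (silyl ether formation) is reliable and does not involve the stereocentre.

Step 9
Reactants: 14 {[(3S)-8-(benzyloxy)octan-3-yl]oxy}(tert-butyl)dimethylsilane
Product: 15 (6S)-6-[(tert-butyldimethylsilyl)oxy]octan-1-ol
Conditions: H2 (1 atm), 10% Pd/C, EtOAc, rt
Reagents that add atoms: none
Why: Hydrogenolysis of the benzyl ether over Pd/C frees the primary alcohol, while the secondary TBS ether is stable in neutral, aprotic ethyl acetate.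

Step 10
Reactants: 15 (6S)-6-[(tert-butyldimethylsilyl)oxy]octan-1-ol
Product: 16 tert-butyl{[(3S)-8-iodooctan-3-yl]oxy}dimethylsilane
Conditions: I2, PPh3, imidazole, CH2Cl2, 0 °C → rt
Reagents that add atoms: iodine, II
Why: Appel-type iodination (PPh3/I2/imidazole) converts the primary alcohol into the iodide by SN2 displacement under buffered conditions that spare the silyl ether.

Step 11
Reactants: 9 7-[3,5-bis(methoxymethoxy)phenyl]heptylmagnesium bromide; 17 acetylene; 16 tert-butyl{[(3S)-8-iodooctan-3-yl]oxy}dimethylsilane
Product: 20 1,3-bis(methoxymethoxy)-5-[(8Z,15S)-15-(tert-butyldimethylsilyloxy)heptadec-8-en-1-yl]benzene, via magnesium dialkylcuprate 18 (not isolated), via Z-dialkenylcuprate 19 (not isolated)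
Conditions: CuBr·SMe2 (0.5 equiv per 9), Et2O/Me2S, −40 °C; HC≡CH (1 equiv per 9, acetone-free, metered), −50 → −25 °C; then 16 (limiting), THF, HMPA, P(OEt)3, −40 °C → rt
Reagents that add atoms: none
Why: Two equivalents of Grignard reagent 9 transmetalate to CuBr to give the magnesium homocuprate 18, whose Cu–C bonds add across the π-bond of acetylene in a four-centre syn carbocupration, so that C7 and copper end up cis on C8=C9 in the dialkenylcuprate 19. This is the Normant-type carbocupration of acetylene by dialkylcuprates, and the in-flask coupling of 19 with the primary iodide 16 (oxidative addition at copper assisted by HMPA and P(OEt)3, then reductive elimination with retention at the sp2 carbon) is the established alkylation of Z-alkenylcuprates used for Z-alkene pheromones. No ring is closed and no stereocentre is created; C15 lies five methylenes from the reacting carbon and is carried through unchanged. The selectivity needed is Z geometry, which follows from syn addition plus retention and from the configurational stability of alkenylcopper species at low temperature. Single insertion is secured by dosing one equivalent of acetylene per alkyl group at −50 to −25 °C, where the alkenylcuprate does not add to a second acetylene, and the exact 2:1 Mg/Cu ratio leaves no free Grignard reagent to deprotonate acetylene. Aryl MOM ethers and the silyl ether are inert to cuprates, and making the iodide the limiting partner compensates for any incomplete transfer of the second alkenyl group.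

Step 12
Reactants: 20 1,3-bis(methoxymethoxy)-5-[(8Z,15S)-15-(tert-butyldimethylsilyloxy)heptadec-8-en-1-yl]benzene
Product: 21 Hansfordiol G, 5-[(8Z,15S)-15-hydroxyheptadec-8-en-1-yl]benzene-1,3-diol
Conditions: HCl (ca. 1 M), MeOH, rt → 45 °C
Reagents that add atoms: none
Why: Acid-catalysed methanolysis cleaves both aryl MOM acetals (acetal exchange) and the secondary TBS ether (solvolysis) in one operation without breaking the C15–O bond, so the (S) configuration and the isolated Z-alkene are preserved.

**Compound list**

1 | 6-bromohexan-1-ol | OCCCCCCBr | starting material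
2 | (6-hydroxyhexyl)triphenylphosphonium bromide | [Br-].OCCCCCC[P+](c1ccccc1)(c1ccccc1)c1ccccc1 | intermediate
3 | 3,5-dihydroxybenzaldehyde | O=Cc1cc(O)cc(O)c1 | starting material
4 | 3,5-bis(methoxymethoxy)benzaldehyde | COCOc1cc(C=O)cc(OCOC)c1 | intermediate
5 | sodium 6-(triphenylphosphoranylidene)hexan-1-olate (ylide alkoxide, not isolated) | [Na+].[O-]CCCCCC=P(c1ccccc1)(c1ccccc1)c1ccccc1 | intermediate
6 | 7-[3,5-bis(methoxymethoxy)phenyl]hept-6-en-1-ol (E/Z mixture) | COCOc1cc(C=CCCCCCO)cc(OCOC)c1 | intermediate
7 | 7-[3,5-bis(methoxymethoxy)phenyl]heptan-1-ol | COCOc1cc(CCCCCCCO)cc(OCOC)c1 | intermediate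
8 | 1-(7-bromoheptyl)-3,5-bis(methoxymethoxy)benzene | COCOc1cc(CCCCCCCBr)cc(OCOC)c1 | intermediate
9 | 7-[3,5-bis(methoxymethoxy)phenyl]heptylmagnesium bromide (ethereal solution) | COCOc1cc(CCCCCCC[Mg]Br)cc(OCOC)c1 | intermediate
10 | (S)-1,2-epoxybutane, (2S)-2-ethyloxirane | CC[C@H]1CO1 | starting material
11 | benzyl 4-bromobutyl ether | BrCCCCOCc1ccccc1 | starting material
12 | 4-(benzyloxy)butylmagnesium bromide (not isolated) | Br[Mg]CCCCOCc1ccccc1 | intermediate
13 | (3S)-8-(benzyloxy)octan-3-ol | CC[C@H](O)CCCCCOCc1ccccc1 | intermediate
14 | {[(3S)-8-(benzyloxy)octan-3-yl]oxy}(tert-butyl)dimethylsilane | CC[C@H](O[Si](C)(C)C(C)(C)C)CCCCCOCc1ccccc1 | intermediate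
15 | (6S)-6-[(tert-butyldimethylsilyl)oxy]octan-1-ol | CC[C@H](O[Si](C)(C)C(C)(C)C)CCCCCO | intermediate
16 | tert-butyl{[(3S)-8-iodooctan-3-yl]oxy}dimethylsilane | CC[C@H](O[Si](C)(C)C(C)(C)C)CCCCCI | intermediate
17 | acetylene | C#C | starting material
18 | bromomagnesium bis{7-[3,5-bis(methoxymethoxy)phenyl]heptyl}cuprate (not isolated) | COCOc1cc(CCCCCCC[Cu-]CCCCCCCc2cc(OCOC)cc(OCOC)c2)cc(OCOC)c1.[Mg+]Br | intermediate
19 | bromomagnesium bis{(1Z)-9-[3,5-bis(methoxymethoxy)phenyl]non-1-en-1-yl}cuprate (not isolated) | COCOc1cc(CCCCCCC/C=C\[Cu-]/C=C\CCCCCCCc2cc(OCOC)cc(OCOC)c2)cc(OCOC)c1.[Mg+]Br | intermediate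
20 | 1,3-bis(methoxymethoxy)-5-[(8Z,15S)-15-(tert-butyldimethylsilyloxy)heptadec-8-en-1-yl]benzene | CC[C@H](O[Si](C)(C)C(C)(C)C)CCCCC/C=C\CCCCCCCc1cc(OCOC)cc(OCOC)c1 | intermediate
21 | Hansfordiol G, 5-[(8Z,15S)-15-hydroxyheptadec-8-en-1-yl]benzene-1,3-diol | CC[C@H](O)CCCCC/C=C\CCCCCCCc1cc(O)cc(O)c1 | target

**Count and risk**

Total step count: 12. Longest linear sequence: 7 steps (steps 2, 3, 4, 5, 6, 11, 12, from 3,5-dihydroxybenzaldehyde).

Steps most likely to fail:

1. Step 11. The processes at risk are insertion of a second acetylene into the alkenyl–copper bond, thermal decay of the alkylcuprate before it adds, and slow alkylation of the alkenylcuprate so that it is merely protonated on work-up. The fallback sets out from 8 and 16 and comes back at 20, forming the same two bonds stepwise through an alkyne. Bromide 8 is treated with lithium acetylide–ethylenediamine complex in DMSO at rt to give 1,3-bis(methoxymethoxy)-5-(non-8-yn-1-yl)benzene F1. Deprotonation of the terminal alkyne with n-BuLi (THF, −78 °C) and alkylation with iodide 16 in THF/DMPU (−78 °C → rt) should give 1,3-bis(methoxymethoxy)-5-[(15S)-15-(tert-butyldimethylsilyloxy)heptadec-8-yn-1-yl]benzene F2. Lindlar semi-hydrogenation (H2, Pd/CaCO3–Pb, quinoline, hexane/EtOAc) should then deliver the Z-alkene 20.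

2. Step 12. The processes at risk are capture of the liberated methoxymethyl cation by the electron-rich resorcinol ring (C-alkylation ortho/para to the oxygens) and stalling after loss of only one MOM group. The fallback sets out from 20 and comes back at 21 in two stages with a cation trap. TBAF in THF at rt removes the silyl ether to give (3S,9Z)-17-[3,5-bis(methoxymethoxy)phenyl]heptadec-9-en-3-ol F3. ZnBr2 with n-PrSH in CH2Cl2 at 0 °C then cleaves both aryl MOM ethers, the thiol intercepting the methoxymethyl fragment, to give 21.

3. Step 3. The processes at risk are aggregation and poor solubility of the doubly deprotonated hydroxyalkylphosphonium salt, giving incomplete ylide formation and low conversion of the aldehyde. The fallback sets out from 4 and comes back at 6, building the chain by olefin metathesis instead. Methylenation of 4 (Ph3PCH3Br, KOt-Bu, THF, 0 °C) gives 1,3-bis(methoxymethoxy)-5-vinylbenzene F4. Cross-metathesis of this styrene with commercial hept-6-en-1-ol (Grubbs second-generation catalyst, CH2Cl2, 40 °C) should give 6, whose geometry is again irrelevant because of step 4.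

**Further compounds**

F1 | step 11 | 1,3-bis(methoxymethoxy)-5-(non-8-yn-1-yl)benzene | COCOc1cc(CCCCCCCC#C)cc(OCOC)c1
F2 | step 11 | 1,3-bis(methoxymethoxy)-5-[(15S)-15-(tert-butyldimethylsilyloxy)heptadec-8-yn-1-yl]benzene | CC[C@H](O[Si](C)(C)C(C)(C)C)CCCCCC#CCCCCCCCc1cc(OCOC)cc(OCOC)c1
F3 | step 12 | (3S,9Z)-17-[3,5-bis(methoxymethoxy)phenyl]heptadec-9-en-3-ol | CC[C@H](O)CCCCC/C=C\CCCCCCCc1cc(OCOC)cc(OCOC)c1
F4 | step 3 | 1,3-bis(methoxymethoxy)-5-vinylbenzene | C=Cc1cc(OCOC)cc(OCOC)c1
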